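**Retrosynthetic overview**
1. The tiglate goes on last but one. O-13 is carried as an aldehyde, so the 2-OH is the only hydroxyl that can be acylated.
2. The γ-lactone is closed last, by oxidative lactonisation of a pentaol whose C11 carries two identical CH2OH groups. Only the one facing the 8β-OH can close, so the cage fixes C11.
3. The tetrahydrofuran ring comes from 5-exo opening of a 4α,5α-epoxide by the 11-OH. This sets C4 and C5.
4. C7–C11 comes from a decarboxylative aldol with diethyl ketomalonate, and the C10 methyl from a cuprate addition, both on a cycloheptadienone made by RCM.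
5. Ring order: cyclopentane (bought, chiral), then cycloheptane, then tetrahydrofuran, then γ-lactone.

Assumption: guaiane numbering of the target is used throughout (C1/C5 ring fusion, C2–C4 five-membered ring, C6–C10 seven-membered ring, C11–C13 side chain, C14 on C10, C15 on C4). α is the face that carries H-1. The enantiopure silyloxy-enone, the organozinc solution, diethyl ketomalonate and tigloyl chloride are bought.

Step 1
Reactants: 1 (S)-4-(tert-butyldimethylsilyloxy)cyclopent-2-en-1-one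
Product: 2 (S)-4-(tert-butyldimethylsilyloxy)-2-iodocyclopent-2-en-1-one
Conditions: I2, pyridine, CH2Cl2, 0 °C → rt
Reagents that add atoms: iodine, II
Why: Johnson α-iodination (pyridine addition, iodination, elimination; Baylis–Hillman type) touches only the enone α-carbon and leaves the silyloxy stereocentre (later C2) intact.

Step 2
Reactants: 2 (S)-4-(tert-butyldimethylsilyloxy)-2-iodocyclopent-2-en-1-one; 3 (3-ethoxy-3-oxopropyl)zinc bromide
Product: 4 ethyl 3-[(3S)-3-(tert-butyldimethylsilyloxy)-5-oxocyclopent-1-en-1-yl]propanoate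
Conditions: Pd(dba)2 (5 mol %), P(2-furyl)3 (10 mol %), THF/DMF, rt
Reagents that add atoms: none
Why: Negishi sp2–sp3 coupling of an α-iodoenone with a zinc homoenolate tolerates ketone, ester and silyl ether and brings in C6–C8.

Step 3
Reactants: 4 ethyl 3-[(3S)-3-(tert-butyldimethylsilyloxy)-5-oxocyclopent-1-en-1-yl]propanoate
Product: 6 ethyl 3-[(4S,5S)-4-(tert-butyldimethylsilyloxy)-2-(trifluoromethylsulfonyloxy)-5-vinylcyclopent-1-en-1-yl]propanoate, via bromomagnesium enolate 5 (not isolated)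
Conditions: vinylMgBr, CuI·2LiCl (15 mol %), THF, −78 °C; then Comins' reagent, −78 → 0 °C
Reagents that add atoms: vinylmagnesium bromide, C=C[Mg]Br; Comins' reagent (N-(5-chloropyridin-2-yl)bis(trifluoromethanesulfonimide)), O=S(=O)(N(c1ccc(Cl)cn1)S(=O)(=O)C(F)(F)F)C(F)(F)F
Why: Copper-catalysed 1,4-addition (prostaglandin two-component coupling) delivers vinyl anti to the 2α-OTBS group and so sets C1 (H-1 α), and the regiodefined enolate is O-triflated before it can equilibrate or lose silanolate.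

Step 4
Reactants: 6 ethyl 3-[(4S,5S)-4-(tert-butyldimethylsilyloxy)-2-(trifluoromethylsulfonyloxy)-5-vinylcyclopent-1-en-1-yl]propanoate
Product: 7 ethyl 3-[(4S,5S)-4-(tert-butyldimethylsilyloxy)-2-methyl-5-vinylcyclopent-1-en-1-yl]propanoate
Conditions: MeZnCl, Pd(PPh3)4 (5 mol %), THF, 50 °C
Reagents that add atoms: methylzinc chloride, C[Zn]Cl
Why: Negishi methylation of the enol triflate fixes the tetrasubstituted C4=C5 alkene with C15, spares the ester and touches no stereocentre.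

Step 5
Reactants: 7 ethyl 3-[(4S,5S)-4-(tert-butyldimethylsilyloxy)-2-methyl-5-vinylcyclopent-1-en-1-yl]propanoate
Product: 9 5-[(4S,5S)-4-(tert-butyldimethylsilyloxy)-2-methyl-5-vinylcyclopent-1-en-1-yl]pent-1-en-3-one, via Weinreb amide 8 (not isolated)
Conditions: MeNH(OMe)·HCl, iPrMgCl, THF, −20 °C; then vinylMgBr, 0 °C; inverse quench into cold 1 M HCl
Reagents that add atoms: vinylmagnesium bromide, C=C[Mg]Br; N,O-dimethylhydroxylamine hydrochloride, CNOC.Cl (its N(OMe)Me group is held only in 8)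
Why: Weinreb ketone synthesis, in which the chelated tetrahedral intermediate stops over-addition and the acidic inverse quench keeps the freed amine from adding to the vinyl ketone.

Step 6
Reactants: 9 5-[(4S,5S)-4-(tert-butyldimethylsilyloxy)-2-methyl-5-vinylcyclopent-1-en-1-yl]pent-1-en-3-one
Product: 10 (1αH)-2α-(tert-butyldimethylsilyloxy)-11,12,13,14-tetranorguaia-4,9-dien-8-one
Conditions: Grubbs II (5 mol %), CH2Cl2 (2 mM), reflux
Reagents that add atoms: none
Why: Ring-closing metathesis joins the two monosubstituted alkenes to the (Z)-cycloheptenone while the tetrasubstituted C4=C5 alkene is inert.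

Step 7
Reactants: 10 (1αH)-2α-(tert-butyldimethylsilyloxy)-11,12,13,14-tetranorguaia-4,9-dien-8-one; 11 diethyl ketomalonate
Product: 14 diethyl (1αH,7αH)-2α-(tert-butyldimethylsilyloxy)-11-hydroxy-8-oxo-14-norguaia-4,9-diene-12,13-dioate, via β-keto acid 12 (not isolated), via carboxy aldol adduct 13 (not isolated)
Conditions: LDA, THF, −78 °C; CO2 (g); AcOH (2 equiv); then 11, −78 → 23 °C
Reagents that add atoms: carbon dioxide, O=C=O (held only in 12 and 13)
Why: Kinetic α′-carboxylation followed by a decarboxylative aldol: the β-keto acid adds to the very electrophilic ketone on the convex α-face, loss of CO2 gives the cross-conjugated dienol, and its ketonisation by protonation again from the convex α-face leaves H-7 α and C11 β, while C11 is not stereogenic because its two esters are alike.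

Step 8
Reactants: 14 diethyl (1αH,7αH)-2α-(tert-butyldimethylsilyloxy)-11-hydroxy-8-oxo-14-norguaia-4,9-diene-12,13-dioate
Product: 15 diethyl (1αH,7αH,10βH)-2α-(tert-butyldimethylsilyloxy)-11-hydroxy-8-oxoguai-4-ene-12,13-dioate
Conditions: Me2CuLi (3 equiv, from MeLi and CuI), Et2O, −78 → −40 °C; aq NH4Cl/NH3
Reagents that add atoms: lithium dimethylcuprate, [Li+].C[Cu-]C
Why: Gilman 1,4-addition puts methyl on C10 from the convex α-face (the β-face is covered by the folded cyclopentene and the 7β side chain), giving 10α-CH3, and the enolate forms toward C9 so C7 is not touched.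

Step 9
Reactants: 15 diethyl (1αH,7αH,10βH)-2α-(tert-butyldimethylsilyloxy)-11-hydroxy-8-oxoguai-4-ene-12,13-dioate
Product: 16 diethyl (1αH,7αH,10βH)-2α,11-dihydroxy-8-oxoguai-4-ene-12,13-dioate
Conditions: HF·pyridine, THF, 0 °C → rt
Reagents that add atoms: none
Why: Fluoride desilylation in a weakly acidic medium avoids retro-aldol and C7 epimerisation and frees the 2α-OH as a directing group.

Step 10
Reactants: 16 diethyl (1αH,7αH,10βH)-2α,11-dihydroxy-8-oxoguai-4-ene-12,13-dioate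
Product: 18 diethyl (1αH,7αH,10βH)-5β,11-epoxy-2α,4α-dihydroxy-8-oxoguaiane-12,13-dioate, via 4α,5α-epoxide 17 (not isolated)
Conditions: mCPBA (1.05 equiv), CH2Cl2, 0 °C; then CSA (10 mol %), rt
Reagents that add atoms: 3-chloroperbenzoic acid, OOC(=O)c1cccc(Cl)c1
Why: Henbest-type hydroxyl-directed Prilezhaev epoxidation attacks the electron-rich C4=C5 alkene on the convex α-face cis to the 2α-OH, and acid-catalysed 5-exo-tet opening at C5 with inversion by the β-disposed 11-OH then sets 4α-OH and 5β-O.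

Step 11
Reactants: 18 diethyl (1αH,7αH,10βH)-5β,11-epoxy-2α,4α-dihydroxy-8-oxoguaiane-12,13-dioate
Product: 19 (1αH,7αH,8αH,10βH)-5β,11-epoxyguaiane-2α,4α,8β,12,13-pentaol
Conditions: LiAlH4 (excess), THF, 0 → 40 °C; Rochelle salt work-up
Reagents that add atoms: none
Why: Global hydride reduction in which hydride reaches C8 from the α-face (the side of the C6 bridge) because the endo ester on C11 shields the β-face, giving 8β-OH, while both esters become identical CH2OH groups so C11 stays non-stereogenic.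

Step 12
Reactants: 19 (1αH,7αH,8αH,10βH)-5β,11-epoxyguaiane-2α,4α,8β,12,13-pentaol
Product: 21 (1αH,7αH,8αH,10βH)-5β,11-epoxy-2α,4α-dihydroxy-13-oxoguaian-8β,12-olide, via lactol aldehyde 20 (not isolated)
Conditions: TEMPO (20 mol %), PhI(OAc)2 (3.3 equiv), CH2Cl2, rt
Reagents that add atoms: none
Why: TEMPO/PhI(OAc)2 oxidation is selective for primary alcohols, only the endo aldehyde can reach the 8β-OH and is carried via the lactol to the cis-γ-lactone (which fixes C11 in the only geometry the cage allows), and the exo CHO remains as a masked O-13 beside the untouched 2-OH and 4-OH.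

Step 13
Reactants: 21 (1αH,7αH,8αH,10βH)-5β,11-epoxy-2α,4α-dihydroxy-13-oxoguaian-8β,12-olide; 22 tigloyl chloride
Product: 23 (1αH,7αH,8αH,10βH)-5β,11-epoxy-4α-hydroxy-13-oxo-2α-tigloyloxyguaian-8β,12-olide
Conditions: Et3N, DMAP (20 mol %), CH2Cl2, 0 °C → rt
Reagents that add atoms: none
Why: DMAP-catalysed acylation meets only one acylable hydroxyl (2α-OH, since 4-OH is tertiary), the non-enolisable aldehyde is inert and the (E)-tiglate geometry is the stable one.

Step 14
Reactants: 23 (1αH,7αH,8αH,10βH)-5β,11-epoxy-4α-hydroxy-13-oxo-2α-tigloyloxyguaian-8β,12-olide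
Product: 24 (1αH,7αH,8αH,10βH)-5β,11-epoxy-4α,13-dihydroxy-2α-tigloyloxyguaian-8β,12-olide (target; 1R,2S,4R,5R,7S,8R,10R,11R)
Conditions: NaBH4, THF/MeOH, −40 °C
Reagents that add atoms: none
Why: Chemoselective borohydride reduction of the activated α-alkoxy aldehyde is far faster than attack on the lactone or the conjugated ester and creates no new stereocentre.

**Compound list**

| No. | Name | SMILES | Role |
|---|---|---|---|
| 1 | (S)-4-(tert-butyldimethylsilyloxy)cyclopent-2-en-1-one | CC(C)(C)[Si](C)(C)O[C@H]1CC(=O)C=C1 | starting material |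
| 2 | (S)-4-(tert-butyldimethylsilyloxy)-2-iodocyclopent-2-en-1-one | CC(C)(C)[Si](C)(C)O[C@H]1CC(=O)C(I)=C1 | intermediate |
| 3 | (3-ethoxy-3-oxopropyl)zinc bromide | CCOC(=O)CC[Zn]Br | starting material |
| 4 | ethyl 3-[(3S)-3-(tert-butyldimethylsilyloxy)-5-oxocyclopent-1-en-1-yl]propanoate | CC(C)(C)[Si](C)(C)O[C@H]1CC(=O)C(CCC(=O)OCC)=C1 | intermediate |
| 5 | bromomagnesium enolate of the vinyl 1,4-adduct (vinyl trans to OTBS) | CC(C)(C)[Si](C)(C)O[C@H]1CC(O[Mg]Br)=C(CCC(=O)OCC)[C@@H]1C=C | intermediate |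
| 6 | ethyl 3-[(4S,5S)-4-(tert-butyldimethylsilyloxy)-2-(trifluoromethylsulfonyloxy)-5-vinylcyclopent-1-en-1-yl]propanoate | CC(C)(C)[Si](C)(C)O[C@H]1CC(OS(=O)(=O)C(F)(F)F)=C(CCC(=O)OCC)[C@@H]1C=C | intermediate |
| 7 | ethyl 3-[(4S,5S)-4-(tert-butyldimethylsilyloxy)-2-methyl-5-vinylcyclopent-1-en-1-yl]propanoate | CC(C)(C)[Si](C)(C)O[C@H]1CC(C)=C(CCC(=O)OCC)[C@@H]1C=C | intermediate |
| 8 | the corresponding N-methoxy-N-methylpropanamide (Weinreb amide) | CC(C)(C)[Si](C)(C)O[C@H]1CC(C)=C(CCC(=O)N(C)OC)[C@@H]1C=C | intermediate |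
| 9 | 5-[(4S,5S)-4-(tert-butyldimethylsilyloxy)-2-methyl-5-vinylcyclopent-1-en-1-yl]pent-1-en-3-one | CC(C)(C)[Si](C)(C)O[C@H]1CC(C)=C(CCC(=O)C=C)[C@@H]1C=C | intermediate |
| 10 | (1αH)-2α-(tert-butyldimethylsilyloxy)-11,12,13,14-tetranorguaia-4,9-dien-8-one | CC(C)(C)[Si](C)(C)O[C@H]1CC(C)=C2CCC(=O)C=C[C@H]12 | intermediate |
| 11 | diethyl ketomalonate | CCOC(=O)C(=O)C(=O)OCC | starting material |
| 12 | 7-carboxylic acid of 10 (β-keto acid, C7 labile) | CC(C)(C)[Si](C)(C)O[C@H]1CC(C)=C2CC(C(=O)O)C(=O)C=C[C@H]12 | intermediate |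
| 13 | 7β-carboxy-7α-[bis(ethoxycarbonyl)hydroxymethyl] adduct of 10 | CC(C)(C)[Si](C)(C)O[C@H]1CC(C)=C2C[C@](C(O)(C(=O)OCC)C(=O)OCC)(C(=O)O)C(=O)C=C[C@H]12 | intermediate |
| 14 | diethyl (1αH,7αH)-2α-(tert-butyldimethylsilyloxy)-11-hydroxy-8-oxo-14-norguaia-4,9-diene-12,13-dioate | CC(C)(C)[Si](C)(C)O[C@H]1CC(C)=C2C[C@H](C(O)(C(=O)OCC)C(=O)OCC)C(=O)C=C[C@H]12 | intermediate |
| 15 | diethyl (1αH,7αH,10βH)-2α-(tert-butyldimethylsilyloxy)-11-hydroxy-8-oxoguai-4-ene-12,13-dioate | CC(C)(C)[Si](C)(C)O[C@H]1CC(C)=C2C[C@H](C(O)(C(=O)OCC)C(=O)OCC)C(=O)C[C@@H](C)[C@H]12 | intermediate |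
| 16 | diethyl (1αH,7αH,10βH)-2α,11-dihydroxy-8-oxoguai-4-ene-12,13-dioate | O[C@H]1CC(C)=C2C[C@H](C(O)(C(=O)OCC)C(=O)OCC)C(=O)C[C@@H](C)[C@H]12 | intermediate |
| 17 | 4α,5α-epoxide of 16 | O[C@H]1C[C@@]4(C)O[C@]45C[C@H](C(O)(C(=O)OCC)C(=O)OCC)C(=O)C[C@@H](C)[C@H]15 | intermediate |
| 18 | diethyl (1αH,7αH,10βH)-5β,11-epoxy-2α,4α-dihydroxy-8-oxoguaiane-12,13-dioate | O[C@H]1C[C@@](C)(O)[C@@]23C[C@H](C(C(=O)OCC)(C(=O)OCC)O3)C(=O)C[C@@H](C)[C@H]12 | intermediate |
| 19 | (1αH,7αH,8αH,10βH)-5β,11-epoxyguaiane-2α,4α,8β,12,13-pentaol | O[C@H]1C[C@@](C)(O)[C@@]23C[C@H](C(CO)(CO)O3)[C@H](O)C[C@@H](C)[C@H]12 | intermediate |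
| 20 | 8β,12-lactol of the 12,13-dialdehyde (anomeric centre undefined) | O[C@H]1C[C@@](C)(O)[C@@]23C[C@H]4[C@@H](C[C@@H](C)[C@H]12)OC(O)[C@@]4(C=O)O3 | intermediate |
| 21 | (1αH,7αH,8αH,10βH)-5β,11-epoxy-2α,4α-dihydroxy-13-oxoguaian-8β,12-olide | O[C@H]1C[C@@](C)(O)[C@@]23C[C@H]4[C@@H](C[C@@H](C)[C@H]12)OC(=O)[C@@]4(C=O)O3 | intermediate |
| 22 | tigloyl chloride ((E)-2-methylbut-2-enoyl chloride) | C/C=C(\C)C(=O)Cl | starting material |
| 23 | (1αH,7αH,8αH,10βH)-5β,11-epoxy-4α-hydroxy-13-oxo-2α-tigloyloxyguaian-8β,12-olide | C/C=C(\C)C(=O)O[C@H]1C[C@@](C)(O)[C@@]23C[C@H]4[C@@H](C[C@@H](C)[C@H]12)OC(=O)[C@@]4(C=O)O3 | intermediate |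
| 24 | (1αH,7αH,8αH,10βH)-5β,11-epoxy-4α,13-dihydroxy-2α-tigloyloxyguaian-8β,12-olide | C/C=C(\C)C(=O)O[C@H]1C[C@@](C)(O)[C@@]23C[C@H]4[C@@H](C[C@@H](C)[C@H]12)OC(=O)[C@@]4(CO)O3 | target |

**Step count**
- Total step count: 14.
- Longest linear sequence: 14 steps (1 → 24). Compounds 3, 11 and 22 are bought.

**Three steps most likely to fail**

**Step 7.** C7 must end contra-steric. If decarboxylation runs ahead of C–C bond formation, the free dienolate adds to 11 on the α-face and the 7-epimer results. The fallback sets C7 by hydride delivery to an sp2 carbon instead of by protonation. It sets out from 10 and comes back at 15.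
- Me2CuLi is added first and gives (1αH,10βH)-2α-(tert-butyldimethylsilyloxy)-11,12,13-trinorguai-4-en-8-one F1.
- TiCl4/pyridine condensation with 11 at the less hindered C7 gives diethyl (1αH,10βH)-2α-(tert-butyldimethylsilyloxy)-8-oxoguaia-4,7(11)-diene-12,13-dioate F2.
- Hantzsch-ester transfer hydrogenation brings hydride to C7 from the convex α-face and gives diethyl (1αH,7αH,10βH)-2α-(tert-butyldimethylsilyloxy)-8-oxoguai-4-ene-12,13-dioate F3.
- Selective deprotonation of the malonate C–H (NaH, 0 °C) and Davis oxaziridine hydroxylation then give 15.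

**Step 10.** The C8 carbonyl oxygen can take part across the ring and capture C5 as a 5,8-hemiketal, or epoxidation can stray to the β-face. The fallback ties up O-8 as the lactone before the ether is made. It sets out from 16 and comes back at 19.
- NaBH4 (α-face attack) and NaOEt-equilibrated lactonisation give ethyl (1αH,7αH,8αH,10βH)-2α,11-dihydroxyguai-4-en-8β,12-olid-13-oate F4, with the ester on the convex face and the 11-OH cis to C6.
- 2-OH-directed epoxidation and acid cyclisation give ethyl (1αH,7αH,8αH,10βH)-5β,11-epoxy-2α,4α-dihydroxyguaian-8β,12-olid-13-oate F5.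
- LiAlH4 reduces F5 to 19.

**Step 12.** Three oxidations must occur on a pentaol without touching the 2-OH, and the step depends on the 8β-OH from step 11. The fallback avoids the polyol and differentiates the two carboxyl carbons through a free acid. It sets out from 18 and comes back at 24.
- Tigloylation of the only secondary OH gives diethyl (1αH,7αH,10βH)-5β,11-epoxy-4α-hydroxy-8-oxo-2α-tigloyloxyguaiane-12,13-dioate F6.
- NaBH4 reduces C8 and the alkoxide closes on the endo ester to give ethyl (1αH,7αH,8αH,10βH)-5β,11-epoxy-4α-hydroxy-2α-tigloyloxyguaian-8β,12-olid-13-oate F7.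
- LiOH (1 equiv, 0 °C; the lactone re-closes on acidification) cleaves the activated exo ester to 5β,11-epoxy-4α-hydroxy-2α-tigloyloxyguaian-8β,12-olid-13-oic acid F8.
- Isobutyl chloroformate/N-methylmorpholine and then NaBH4 reduce only the mixed anhydride to 24.

**Further compounds**
F1 | step 7 | (1αH,10βH)-2α-(tert-butyldimethylsilyloxy)-11,12,13-trinorguai-4-en-8-one | CC(C)(C)[Si](C)(C)O[C@H]1CC(C)=C2CCC(=O)C[C@@H](C)[C@H]12
F2 | step 7 | diethyl (1αH,10βH)-2α-(tert-butyldimethylsilyloxy)-8-oxoguaia-4,7(11)-diene-12,13-dioate | CC(C)(C)[Si](C)(C)O[C@H]1CC(C)=C2CC(=C(C(=O)OCC)C(=O)OCC)C(=O)C[C@@H](C)[C@H]12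
F3 | step 7 | diethyl (1αH,7αH,10βH)-2α-(tert-butyldimethylsilyloxy)-8-oxoguai-4-ene-12,13-dioate | CC(C)(C)[Si](C)(C)O[C@H]1CC(C)=C2C[C@H](C(C(=O)OCC)C(=O)OCC)C(=O)C[C@@H](C)[C@H]12
F4 | step 10 | ethyl (1αH,7αH,8αH,10βH)-2α,11-dihydroxyguai-4-en-8β,12-olid-13-oate | O[C@H]1CC(C)=C2C[C@H]3[C@@H](C[C@@H](C)[C@H]12)OC(=O)[C@@]3(C(=O)OCC)O
F5 | step 10 | ethyl (1αH,7αH,8αH,10βH)-5β,11-epoxy-2α,4α-dihydroxyguaian-8β,12-olid-13-oate | O[C@H]1C[C@@](C)(O)[C@@]23C[C@H]4[C@@H](C[C@@H](C)[C@H]12)OC(=O)[C@@]4(C(=O)OCC)O3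
F6 | step 12 | diethyl (1αH,7αH,10βH)-5β,11-epoxy-4α-hydroxy-8-oxo-2α-tigloyloxyguaiane-12,13-dioate | C/C=C(\C)C(=O)O[C@H]1C[C@@](C)(O)[C@@]23C[C@H](C(C(=O)OCC)(C(=O)OCC)O3)C(=O)C[C@@H](C)[C@H]12
F7 | step 12 | ethyl (1αH,7αH,8αH,10βH)-5β,11-epoxy-4α-hydroxy-2α-tigloyloxyguaian-8β,12-olid-13-oate | C/C=C(\C)C(=O)O[C@H]1C[C@@](C)(O)[C@@]23C[C@H]4[C@@H](C[C@@H](C)[C@H]12)OC(=O)[C@@]4(C(=O)OCC)O3
F8 | step 12 | 5β,11-epoxy-4α-hydroxy-2α-tigloyloxyguaian-8β,12-olid-13-oic acid | C/C=C(\C)C(=O)O[C@H]1C[C@@](C)(O)[C@@]23C[C@H]4[C@@H](C[C@@H](C)[C@H]12)OC(=O)[C@@]4(C(=O)O)O3
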